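**Retrosynthetic overview**

1. Target ⇒ macrocyclic tertiary α-ketol (the C8 methacrylate and C10 acetate are put on last). The ten-membered ring is opened at C1–C10: the C1 aldehyde reacts as an acyl anion (carbene-catalysed crossed benzoin) with the C10 methyl ketone, creating the C1 ketone, the C10 carbinol and its configuration in one step.
2. Seco keto-aldehyde ⇒ one ozonolysis of a diene: the nerol-type trisubstituted alkene gives the C1 aldehyde, and a methallyl group, added to a C8 aldehyde by asymmetric methallylboration (sets C8), gives the C10 ketone.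
3. All-cis γ-lactone ⇒ indium Barbier allylation/lactonisation of an epoxy aldehyde with a (Z)-2-(bromomethyl)enoate (sets C6, C7), then conjugate borylation/protonation/oxidation (sets C11, brings in O13).
4. Building blocks: nerol (Sharpless epoxidation sets C4, C5); methyl acrylate and (tert-butyldimethylsilyloxy)acetaldehyde (Baylis–Hillman, SN2′ bromination).
5. Ring order: epoxide → γ-lactone → ten-membered carbocycle (last).

Assumption: locants follow germacranolide numbering (C1 ketone, C4–C5 epoxide, O on C6 in the lactone, C8 methacrylate, C10 acetate, C13 acetoxymethyl); read from the SMILES, the target is (4R,5S,6S,7S,8S,10R,11R), with a cis-4,5-epoxide and H6, H7, H11 on one face of the lactone.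

**Route**

Step 1
Reactants: 1 nerol
Product: 2 (2S,3R)-2,3-epoxynerol
Conditions: Ti(OiPr)4 (5 mol%), L-(+)-diethyl tartrate (7 mol%), tBuOOH (2 equiv, decane), 4 Å MS, CH2Cl2, −20 °C
Reagents that add atoms: tert-butyl hydroperoxide, CC(C)(C)OO
Why: Sharpless asymmetric epoxidation; the L-(+)-tartrate catalyst delivers oxygen to the allylic-alcohol face that gives (2S,3R) (C5 S and C4 R of the target) and leaves the remote trisubstituted alkene untouched.

Step 2
Reactants: 2 (2S,3R)-2,3-epoxynerol
Product: 3 (2R,3R)-3-methyl-3-(4-methylpent-3-en-1-yl)oxirane-2-carbaldehyde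
Conditions: Dess–Martin periodinane, pyridine, CH2Cl2, 0 °C → rt; used crude
Reagents that add atoms: none
Why: Dess–Martin oxidation under buffered conditions; the α-carbon is an epoxide carbon and does not epimerise (the descriptor changes only through CIP priorities).

Step 3
Reactants: 4 (tert-butyldimethylsilyloxy)acetaldehyde; 5 methyl acrylate
Product: 6 methyl 4-[(tert-butyldimethylsilyl)oxy]-3-hydroxy-2-methylidenebutanoate (racemic)
Conditions: DABCO (1 equiv), 5 (2 equiv), 1,4-dioxane/H2O 1:1, rt, 48 h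
Reagents that add atoms: none
Why: Morita–Baylis–Hillman reaction of an activated α-oxy aldehyde; the carbinol centre becomes sp2 in the next step, so no stereocontrol is needed.

Step 4
Reactants: 6 Baylis–Hillman adduct
Product: 7 methyl (Z)-2-(bromomethyl)-4-[(tert-butyldimethylsilyl)oxy]but-2-enoate
Conditions: NBS (1.5 equiv), Me2S (1.6 equiv), CH2Cl2, 0 °C → rt
Reagents that add atoms: N-bromosuccinimide, O=C1CCC(=O)N1Br
Why: Corey–Kim-type activation of the hydroxyl as an alkoxysulfonium ion and SN2′ attack of bromide (allylic transposition) gives the thermodynamically preferred (Z)-bromide under acid-free conditions that spare the silyl ether.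

Step 5
Reactants: 3 epoxy aldehyde; 7 allylic bromide
Product: 9 (4S,5S)-4-{[tert-butyl(dimethyl)silyl]oxymethyl}-3-methylidene-5-[(2S,3R)-3-methyl-3-(4-methylpent-3-en-1-yl)oxiran-2-yl]oxolan-2-one, via syn-hydroxy ester 8 (not isolated)
Conditions: In powder (1.5 equiv), THF/H2O 3:1, rt; extract; DBU (5 mol%), CH2Cl2, 0 °C → rt
Reagents that add atoms: none
Why: Indium-mediated Barbier allylation: the γ-carbon of the (Z)-allyl metal attacks through a Zimmerman–Traxler chair with CH2OTBS axial (syn adduct, hence the cis-lactone at C6/C7), the epoxy aldehyde reacts in the Felkin–Anh sense (epoxide C–O anti to the incoming carbon, reinforced by the cis substituent; anti epoxy alcohol at C5/C6), and base-catalysed transesterification closes the γ-lactone.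

Step 6
Reactants: 9 α-methylene lactone
Product: 11 (3R,4S,5S)-4-{[tert-butyl(dimethyl)silyl]oxymethyl}-3-(hydroxymethyl)-5-[(2S,3R)-3-methyl-3-(4-methylpent-3-en-1-yl)oxiran-2-yl]oxolan-2-one, via pinacol boronate 10 (not isolated)
Conditions: CuCl (5 mol%), Xantphos (5 mol%), NaOtBu (8 mol%), B2pin2 (1.1 equiv), MeOH (2 equiv), THF, 0 °C → rt; then NaBO3·4H2O (5 equiv), THF/H2O, rt
Reagents that add atoms: bis(pinacolato)diboron, CC1(C)OB(OC1(C)C)B1OC(C)(C)C(C)(C)O1 (boron of 10); sodium perborate tetrahydrate, [Na+].[Na+].O[B-]1(O)OO[B-](O)(O)OO1 as the hydrate (oxygen of the C13 hydroxyl)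
Why: Copper-catalysed conjugate borylation: the copper boryl adds to the exocyclic enoate and the enolate is protonated by MeOH on the lactone face opposite the two cis substituents at C6 and C7, which sets C11 with the CH2B group cis to them; perborate then oxidises the primary C–B bond.

Step 7
Reactants: 11 primary alcohol
Product: 12 [(3R,4S,5S)-4-{[tert-butyl(dimethyl)silyl]oxymethyl}-5-[(2S,3R)-3-methyl-3-(4-methylpent-3-en-1-yl)oxiran-2-yl]-2-oxooxolan-3-yl]methyl acetate
Conditions: Ac2O (1.5 equiv), pyridine, DMAP (5 mol%), CH2Cl2, 0 °C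
Reagents that add atoms: acetic anhydride, CC(=O)OC(C)=O
Why: DMAP-catalysed acetylation of the only free hydroxyl; the mild base and low temperature avoid β-elimination of the new acetate and epimerisation at C11.

Step 8
Reactants: 12 silyl ether
Product: 13 [(3R,4S,5S)-4-(hydroxymethyl)-5-[(2S,3R)-3-methyl-3-(4-methylpent-3-en-1-yl)oxiran-2-yl]-2-oxooxolan-3-yl]methyl acetate
Conditions: HF·pyridine, pyridine, THF, 0 °C → rt
Reagents that add atoms: none
Why: Fluoride-mediated silyl ether cleavage under buffered, slightly acidic conditions, which suppress acetate migration, translactonisation and elimination and are known to spare trisubstituted epoxides.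

Step 9
Reactants: 13 primary alcohol
Product: 14 [(3R,4R,5S)-4-formyl-5-[(2S,3R)-3-methyl-3-(4-methylpent-3-en-1-yl)oxiran-2-yl]-2-oxooxolan-3-yl]methyl acetate
Conditions: Dess–Martin periodinane, pyridine, CH2Cl2, 0 °C; crude aldehyde used at once
Reagents that add atoms: none
Why: Dess–Martin oxidation under buffered non-basic conditions keeps the epimerisable C7 centre intact (its descriptor changes only through CIP priorities).

Step 10
Reactants: 14 aldehyde
Product: 15 [(3R,4S,5S)-4-[(1S)-1-hydroxy-3-methylbut-3-en-1-yl]-5-[(2S,3R)-3-methyl-3-(4-methylpent-3-en-1-yl)oxiran-2-yl]-2-oxooxolan-3-yl]methyl acetate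
Conditions: (−)-Ipc2BOMe (1.5 equiv), methallylmagnesium chloride (1.45 equiv), Et2O, 0 °C → rt; then 14, −78 °C, 3 h; then NaBO3·4H2O, THF/H2O, rt
Reagents that add atoms: methallylmagnesium chloride, C=C(C)C[Mg]Cl, transferred through (−)-B-methallyldiisopinocampheylborane made in the flask, CC(=C)CB([C@@H]1C[C@@H]2C[C@H]([C@H]1C)C2(C)C)[C@@H]1C[C@@H]2C[C@H]([C@H]1C)C2(C)C
Why: Brown asymmetric methallylboration: the reagent derived from (+)-α-pinene adds through a chair transition state under reagent control to give the (8S) carbinol, fast enough at −78 °C to avoid epimerisation at C7, and does not touch esters or the epoxide.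

Step 11
Reactants: 15 diene
Product: 16 [(3R,4S,5S)-4-[(1S)-1-hydroxy-3-oxobutyl]-5-[(2S,3R)-3-methyl-3-(3-oxopropyl)oxiran-2-yl]-2-oxooxolan-3-yl]methyl acetate
Conditions: O3, CH2Cl2, −78 °C; then Me2S, −78 °C → rt; used directly
Reagents that add atoms: ozone, [O-][O+]=O
Why: Ozonolysis (Criegee mechanism, reductive work-up) cleaves both electron-rich alkenes, the trisubstituted one to the C1 aldehyde and the 1,1-disubstituted one to the C10 methyl ketone, without touching any stereocentre.

Step 12
Reactants: 16 keto-aldehyde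
Product: 17 (4R,5S,6S,7S,8S,10R,11R)-13-acetoxy-4,5-epoxy-8,10-dihydroxy-1-oxogermacran-12,6-olide
Conditions: cis-2-(pentafluorophenyl)-5a,10b-dihydro-4H,6H-indeno[2,1-b][1,2,4]triazolo[4,3-d][1,4]oxazin-2-ium tetrafluoroborate (C18H11BF9N3O, 20 mol%) of the handedness required for the (10R) ketol, iPr2NEt (20 mol%), toluene, 40 °C, 16 added by syringe pump over 12 h to 0.002 M
Reagents that add atoms: none
Why: Proposed new method: the triazolylidene adds to the unhindered C1 aldehyde to give the Breslow enaminol (acyl anion equivalent), whose C1 attacks the C10 methyl ketone and, after proton transfer and loss of the carbene, leaves the tertiary α-ketol and the closed ten-membered ring; the closest known reaction is the intramolecular crossed aldehyde–ketone benzoin (five- and six-membered rings), here run at high dilution with the cis-epoxide and cis-lactone as turn elements, and the C10 configuration is set by the chiral carbene acting on the preorganised chain (the sense cannot be predicted with confidence for a macrocycle and must be confirmed on the product).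

Step 13
Reactants: 17 ketol diol
Product: 18 (4R,5S,6S,7S,8S,10R,11R)-13-acetoxy-4,5-epoxy-10-hydroxy-8-(methacryloyloxy)-1-oxogermacran-12,6-olide
Conditions: methacrylic anhydride (1.5 equiv), Et3N, DMAP (10 mol%), CH2Cl2, 0 °C → rt
Reagents that add atoms: methacrylic anhydride, C=C(C)C(=O)OC(=O)C(C)=C
Why: DMAP-catalysed (Steglich-type) acylation; the secondary C8 hydroxyl reacts far faster than the tertiary C10 hydroxyl, so only the 8-ester forms.

Step 14
Reactants: 18 tertiary alcohol
Product: 19 CNP0166747.1, (4R,5S,6S,7S,8S,10R,11R)-10,13-diacetoxy-4,5-epoxy-8-(methacryloyloxy)-1-oxogermacran-12,6-olide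
Conditions: Ac2O (20 equiv), DMAP (2 equiv), CH2Cl2, 35 °C, 24–48 h
Reagents that add atoms: acetic anhydride, CC(=O)OC(C)=O
Why: DMAP-catalysed acetylation under forcing but acid-free conditions acylates the remaining tertiary α-ketol hydroxyl with retention at C10 (the C–O bond is not broken) and spares the epoxide.

**Compound list**

1 | nerol, (2Z)-3,7-dimethylocta-2,6-dien-1-ol | CC(C)=CCC/C(C)=C\CO | starting material
2 | (2S,3R)-2,3-epoxynerol, [(2S,3R)-3-methyl-3-(4-methylpent-3-en-1-yl)oxiran-2-yl]methanol | CC(C)=CCC[C@@]1(C)O[C@H]1CO | intermediate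
3 | (2R,3R)-3-methyl-3-(4-methylpent-3-en-1-yl)oxirane-2-carbaldehyde | CC(C)=CCC[C@@]1(C)O[C@H]1C=O | intermediate
4 | (tert-butyldimethylsilyloxy)acetaldehyde | CC(C)(C)[Si](C)(C)OCC=O | starting material
5 | methyl acrylate | C=CC(=O)OC | starting material
6 | methyl 4-[(tert-butyldimethylsilyl)oxy]-3-hydroxy-2-methylidenebutanoate (racemic) | C=C(C(=O)OC)C(O)CO[Si](C)(C)C(C)(C)C | intermediate
7 | methyl (Z)-2-(bromomethyl)-4-[(tert-butyldimethylsilyl)oxy]but-2-enoate | COC(=O)/C(CBr)=C/CO[Si](C)(C)C(C)(C)C | intermediate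
8 | methyl (3S,4S)-3-{[tert-butyl(dimethyl)silyl]oxymethyl}-4-hydroxy-2-methylidene-4-[(2S,3R)-3-methyl-3-(4-methylpent-3-en-1-yl)oxiran-2-yl]butanoate (syn-hydroxy ester) | CC(C)=CCC[C@@]1(C)O[C@H]1[C@@H](O)[C@H](CO[Si](C)(C)C(C)(C)C)C(=C)C(=O)OC | intermediate
9 | (4S,5S)-4-{[tert-butyl(dimethyl)silyl]oxymethyl}-3-methylidene-5-[(2S,3R)-3-methyl-3-(4-methylpent-3-en-1-yl)oxiran-2-yl]oxolan-2-one | CC(C)=CCC[C@@]1(C)O[C@H]1[C@H]1OC(=O)C(=C)[C@H]1CO[Si](C)(C)C(C)(C)C | intermediate
10 | (3S,4S,5S)-4-{[tert-butyl(dimethyl)silyl]oxymethyl}-5-[(2S,3R)-3-methyl-3-(4-methylpent-3-en-1-yl)oxiran-2-yl]-3-[(4,4,5,5-tetramethyl-1,3,2-dioxaborolan-2-yl)methyl]oxolan-2-one (pinacol boronate) | CC(C)=CCC[C@@]1(C)O[C@H]1[C@H]1OC(=O)[C@@H](CB2OC(C)(C)C(C)(C)O2)[C@H]1CO[Si](C)(C)C(C)(C)C | intermediate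
11 | (3R,4S,5S)-4-{[tert-butyl(dimethyl)silyl]oxymethyl}-3-(hydroxymethyl)-5-[(2S,3R)-3-methyl-3-(4-methylpent-3-en-1-yl)oxiran-2-yl]oxolan-2-one | CC(C)=CCC[C@@]1(C)O[C@H]1[C@H]1OC(=O)[C@@H](CO)[C@H]1CO[Si](C)(C)C(C)(C)C | intermediate
12 | [(3R,4S,5S)-4-{[tert-butyl(dimethyl)silyl]oxymethyl}-5-[(2S,3R)-3-methyl-3-(4-methylpent-3-en-1-yl)oxiran-2-yl]-2-oxooxolan-3-yl]methyl acetate | CC(C)=CCC[C@@]1(C)O[C@H]1[C@H]1OC(=O)[C@@H](COC(C)=O)[C@H]1CO[Si](C)(C)C(C)(C)C | intermediate
13 | [(3R,4S,5S)-4-(hydroxymethyl)-5-[(2S,3R)-3-methyl-3-(4-methylpent-3-en-1-yl)oxiran-2-yl]-2-oxooxolan-3-yl]methyl acetate | CC(C)=CCC[C@@]1(C)O[C@H]1[C@H]1OC(=O)[C@@H](COC(C)=O)[C@H]1CO | intermediate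
14 | [(3R,4R,5S)-4-formyl-5-[(2S,3R)-3-methyl-3-(4-methylpent-3-en-1-yl)oxiran-2-yl]-2-oxooxolan-3-yl]methyl acetate | CC(C)=CCC[C@@]1(C)O[C@H]1[C@H]1OC(=O)[C@@H](COC(C)=O)[C@H]1C=O | intermediate
15 | [(3R,4S,5S)-4-[(1S)-1-hydroxy-3-methylbut-3-en-1-yl]-5-[(2S,3R)-3-methyl-3-(4-methylpent-3-en-1-yl)oxiran-2-yl]-2-oxooxolan-3-yl]methyl acetate | CC(C)=CCC[C@@]1(C)O[C@H]1[C@H]1OC(=O)[C@@H](COC(C)=O)[C@H]1[C@@H](O)CC(C)=C | intermediate
16 | [(3R,4S,5S)-4-[(1S)-1-hydroxy-3-oxobutyl]-5-[(2S,3R)-3-methyl-3-(3-oxopropyl)oxiran-2-yl]-2-oxooxolan-3-yl]methyl acetate (seco keto-aldehyde) | O=CCC[C@@]1(C)O[C@H]1[C@H]1OC(=O)[C@@H](COC(C)=O)[C@H]1[C@@H](O)CC(C)=O | intermediate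
17 | (4R,5S,6S,7S,8S,10R,11R)-13-acetoxy-4,5-epoxy-8,10-dihydroxy-1-oxogermacran-12,6-olide | O[C@H]1C[C@@](C)(O)C(=O)CC[C@@]2(C)O[C@H]2[C@H]2OC(=O)[C@@H](COC(C)=O)[C@H]21 | intermediate
18 | (4R,5S,6S,7S,8S,10R,11R)-13-acetoxy-4,5-epoxy-10-hydroxy-8-(methacryloyloxy)-1-oxogermacran-12,6-olide | C=C(C)C(=O)O[C@H]1C[C@@](C)(O)C(=O)CC[C@@]2(C)O[C@H]2[C@H]2OC(=O)[C@@H](COC(C)=O)[C@H]21 | intermediate
19 | CNP0166747.1, (4R,5S,6S,7S,8S,10R,11R)-10,13-diacetoxy-4,5-epoxy-8-(methacryloyloxy)-1-oxogermacran-12,6-olide | C=C(C)C(=O)O[C@H]1C[C@@](C)(OC(C)=O)C(=O)CC[C@@]2(C)O[C@H]2[C@H]2OC(=O)[C@@H](COC(C)=O)[C@H]21 | target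

**Step count and risks**

Total: 14 steps. Longest linear sequence: 12 steps (nerol → 19 through steps 1, 2 and 5–14); the bromide branch (steps 3, 4) is 2 steps.

Steps most likely to fail:

Step 12 (macrocyclic crossed benzoin). Ten-membered ring closure by a reversible carbene-catalysed addition is unprecedented. Strain may favour the open form or dimers, the C10 facial selectivity is not predictable, and the base could eliminate the C13 acetate. Fallback: setting out from 16, SmI2 (2.5 equiv, THF, tBuOH, −78 °C → rt, high dilution) generates the C1 ketyl, which adds to the C10 ketone in a pinacol macrocyclisation to give the macrocyclic 1,8,10-triol F1. Chemoselective oxidation of the secondary carbinol of its vicinal diol with [(neocuproine)Pd(OAc)]2(OTf)2 (a divalent palladium catalyst) and benzoquinone in MeCN/H2O then returns to ketol 17.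

Step 5 (Barbier allylation/lactonisation). Three things can go wrong: the Felkin and syn preferences may not combine cleanly, the allyl metal may suffer 1,4-elimination of the silyloxy group, and DBU may isomerise the exocyclic alkene. Fallback: setting out from 7, borylation with B2pin2 and Pd2(dba)3 (zerovalent palladium) in toluene at 50 °C gives the isolable allylboronate F2. Heating F2 with aldehyde 3 in toluene (80 °C, no Lewis acid) effects a closed-transition-state allylboration that, after hydrolytic work-up, returns to hydroxy ester 8, which is lactonised as before to 9.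

Step 10 (methallylboration of the hindered, epimerisable all-cis aldehyde). Reagent control may be eroded by the substrate, or C7 may epimerise in steps 9–10. Fallback: setting out from 14, a D-proline-catalysed (30 mol%) aldol reaction with acetone (acetone/DMSO 1:4, rt) gives the β-hydroxy ketone F3 with the (8S) configuration under catalyst control. Ozonolysis of its remaining alkene (O3, CH2Cl2, −78 °C; Me2S) returns to keto-aldehyde 16.

**Further compounds**

F1 | step 12 | (4R,5S,6S,7S,8S,10R,11R)-13-acetoxy-4,5-epoxy-1,8,10-trihydroxygermacran-12,6-olide (mixture of C1 epimers) | O[C@H]1C[C@@](C)(O)C(O)CC[C@@]2(C)O[C@H]2[C@H]2OC(=O)[C@@H](COC(C)=O)[C@H]21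
F2 | step 5 | methyl (E)-4-[(tert-butyldimethylsilyl)oxy]-2-[(4,4,5,5-tetramethyl-1,3,2-dioxaborolan-2-yl)methyl]but-2-enoate | COC(=O)/C(CB1OC(C)(C)C(C)(C)O1)=C/CO[Si](C)(C)C(C)(C)C
F3 | step 10 | [(3R,4S,5S)-4-[(1S)-1-hydroxy-3-oxobutyl]-5-[(2S,3R)-3-methyl-3-(4-methylpent-3-en-1-yl)oxiran-2-yl]-2-oxooxolan-3-yl]methyl acetate | CC(C)=CCC[C@@]1(C)O[C@H]1[C@H]1OC(=O)[C@@H](COC(C)=O)[C@H]1[C@@H](O)CC(C)=O
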